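**Retrosynthetic overview**

- Endgame: a di-tert-butylsilylene bridge (fluoride) and two MOM ethers (acid) are removed from a silicon-bridged indenone.
- Key disconnection: the five-membered ring is closed last, C3–C3a and C1–C2 together, by a palladium-catalysed annulation of an ortho-iodobenzaldehyde (ring A) onto a diarylalkyne (ring B = orcinol ring, ring C = aryl ether ring, ring D = benzoate ring).
- Enabling feature: the oxygen on C4 of ring A and one ortho oxygen of ring B (the 2,6-dihydroxy-4-methylphenyl group on C3) lie on either side of the new C3–C3a bond. One silicon atom can span them as an eight-membered 1,3-dioxa-2-silocine (O–Si–O, C4, C3a, C3, C1′ and C2′ of ring B), which makes the first C–C bond intramolecular and so fixes which alkyne carbon and which ring-A carbon react.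
- Alkyne: Sonogashira coupling of a 2-iodoorcinol derivative with a terminal alkyne made (Ohira–Bestmann) from the ring C/ring D diaryl ether aldehyde (Ullmann coupling).
- Rings A and C come from one iodinated 3-hydroxy-5-methoxybenzaldehyde. Order of ring formation: diaryl ether link, alkyne, then the silicon ring and the indenone ring in the key step.

Key step: step 13

Remark: the target has no stereocentre, and rotation about its aryl–indenone and aryl–oxygen bonds is taken as free, so nothing stereochemical has to be set. The three starting materials are taken as commercial.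

**Route**

Step 1
Reactants: 1 3-hydroxy-5-methoxybenzaldehyde
Product: 2 3-formyl-5-methoxyphenyl acetate
Conditions: Ac2O, pyridine, CH2Cl2, 0 °C → rt
Reagents that add atoms: acetic anhydride, CC(=O)OC(C)=O
Why: O-acetylation (nucleophilic acyl substitution) turns the phenol from the strongest donor on the ring into a weak one, so that the methoxy group alone directs the next substitution.

Step 2
Reactants: 2 3-formyl-5-methoxyphenyl acetate
Product: 3 3-formyl-2-iodo-5-methoxyphenyl acetate
Conditions: NIS, TFA (cat.), MeCN, rt
Reagents that add atoms: N-iodosuccinimide, O=C1CCC(=O)N1I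
Why: Electrophilic aromatic iodination should go para to the methoxy group, that is at the carbon between CHO and OAc, as it does when 3-methoxyphenyl acetate is iodinated to 2-iodo-5-methoxyphenyl acetate.

Step 3
Reactants: 3 3-formyl-2-iodo-5-methoxyphenyl acetate
Product: 4 3-hydroxy-2-iodo-5-methoxybenzaldehyde
Conditions: K2CO3 (cat.), MeOH, 0 °C
Reagents that add atoms: none
Why: Base-catalysed methanolysis (transesterification) of the aryl acetate frees the phenol without touching the aldehyde or the aryl iodide.

Step 4
Reactants: 4 3-hydroxy-2-iodo-5-methoxybenzaldehyde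
Product: 5 2-iodo-5-methoxy-3-(methoxymethoxy)benzaldehyde
Conditions: MOMCl, i-Pr2NEt, CH2Cl2, 0 °C → rt
Reagents that add atoms: chloromethyl methyl ether, COCCl
Why: Williamson-type O-alkylation gives the methoxymethyl ether, a small ortho group that is stable to the copper/base coupling and to every later step up to the final acid treatment.

Step 5
Reactants: 5 2-iodo-5-methoxy-3-(methoxymethoxy)benzaldehyde; 6 methyl 2,6-dihydroxy-4-methylbenzoate (3 equiv)
Product: 7 methyl 2-[2-formyl-4-methoxy-6-(methoxymethoxy)phenoxy]-6-hydroxy-4-methylbenzoate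
Conditions: CuI (20 mol%), picolinic acid (40 mol%), K3PO4, DMSO, 90 °C
Reagents that add atoms: none
Why: Ullmann diaryl ether coupling, helped by the ortho-formyl group of the iodide; diol 6 is symmetrical and in excess so that one of its two equivalent OH groups is arylated while the other stays hydrogen-bonded to the ester.

Step 6
Reactants: 7 methyl 2-[2-formyl-4-methoxy-6-(methoxymethoxy)phenoxy]-6-hydroxy-4-methylbenzoate
Product: 8 methyl 2-[2-ethynyl-4-methoxy-6-(methoxymethoxy)phenoxy]-6-hydroxy-4-methylbenzoate
Conditions: dimethyl (1-diazo-2-oxopropyl)phosphonate, K2CO3, MeOH, rt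
Reagents that add atoms: dimethyl (1-diazo-2-oxopropyl)phosphonate, COP(=O)(OC)C(=[N+]=[N-])C(C)=O
Why: Seyferth–Gilbert homologation in its Ohira–Bestmann form converts the aryl aldehyde into the terminal alkyne under conditions in which exchange of the methyl ester with methanol is degenerate.

Step 7
Reactants: 9 orcinol (5-methylbenzene-1,3-diol)
Product: 10 2-iodo-5-methylbenzene-1,3-diol
Conditions: I2, NaHCO3, H2O/THF, 0 °C
Reagents that add atoms: iodine, II
Why: Electrophilic iodination of the resorcinol in aqueous hydrogen carbonate goes to the carbon between the two hydroxyl groups, as known for resorcinol itself.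

Step 8
Reactants: 10 2-iodo-5-methylbenzene-1,3-diol
Product: 11 2-iodo-3-(methoxymethoxy)-5-methylphenol
Conditions: NaH (1.0 equiv), MOMCl (1.0 equiv), THF/DMF, 0 °C
Reagents that add atoms: chloromethyl methyl ether, COCCl
Why: Williamson mono-O-alkylation through the monosodium phenoxide of a symmetrical diol, which is statistical, so the bis-ether is removed and the recovered diol recycled.

Step 9
Reactants: 11 2-iodo-3-(methoxymethoxy)-5-methylphenol
Product: 12 2-iodo-3-(methoxymethoxy)-5-methylphenyl acetate
Conditions: Ac2O, Et3N, DMAP (cat.), CH2Cl2, rt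
Reagents that add atoms: acetic anhydride, CC(=O)OC(C)=O
Why: O-acetylation masks the remaining ortho hydroxyl so that the ortho-alkynylphenol cannot cyclise to a benzofuran during the palladium/copper coupling.

Step 10
Reactants: 8 methyl 2-[2-ethynyl-4-methoxy-6-(methoxymethoxy)phenoxy]-6-hydroxy-4-methylbenzoate; 12 2-iodo-3-(methoxymethoxy)-5-methylphenyl acetate
Product: 13 methyl 2-[2-{[2-acetoxy-6-(methoxymethoxy)-4-methylphenyl]ethynyl}-4-methoxy-6-(methoxymethoxy)phenoxy]-6-hydroxy-4-methylbenzoate
Conditions: PdCl2(PPh3)2 (5 mol%), CuI (10 mol%), Et3N, DMF, 60 °C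
Reagents that add atoms: none
Why: Sonogashira coupling of the terminal alkyne with the di-ortho-oxygenated aryl iodide, which couples on gentle heating while the aryl acetate, the MOM ethers and the free salicylate OH stay inert.

Step 11
Reactants: 13 methyl 2-[2-{[2-acetoxy-6-(methoxymethoxy)-4-methylphenyl]ethynyl}-4-methoxy-6-(methoxymethoxy)phenoxy]-6-hydroxy-4-methylbenzoate
Product: 14 methyl 6-hydroxy-2-[2-{[2-hydroxy-6-(methoxymethoxy)-4-methylphenyl]ethynyl}-4-methoxy-6-(methoxymethoxy)phenoxy]-4-methylbenzoate
Conditions: K2CO3 (cat.), MeOH/THF, 0 °C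
Reagents that add atoms: none
Why: Cold base-catalysed methanolysis removes only the aryl acetate, and at this temperature in the absence of copper or palladium the freed ortho-alkynylphenol should not undergo 5-endo cyclisation.

Step 12
Reactants: 4 3-hydroxy-2-iodo-5-methoxybenzaldehyde; 14 methyl 6-hydroxy-2-[2-{[2-hydroxy-6-(methoxymethoxy)-4-methylphenyl]ethynyl}-4-methoxy-6-(methoxymethoxy)phenoxy]-4-methylbenzoate
Product: 16 methyl 2-[2-({2-[di-tert-butyl(3-formyl-2-iodo-5-methoxyphenoxy)silyl]oxy-6-(methoxymethoxy)-4-methylphenyl}ethynyl)-4-methoxy-6-(methoxymethoxy)phenoxy]-6-hydroxy-4-methylbenzoate (silyl ketal), via aryloxysilyl triflate 15 (not isolated)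
Conditions: 4, t-Bu2Si(OTf)2 (1.0 equiv), 2,6-lutidine, CH2Cl2, −78 → 0 °C; then 14, DMAP (cat.), rt → 40 °C
Reagents that add atoms: di-tert-butylsilyl bis(trifluoromethanesulfonate), CC(C)(C)[Si](OS(=O)(=O)C(F)(F)F)(OS(=O)(=O)C(F)(F)F)C(C)(C)C
Why: Stepwise silylation with a silyl bis(triflate) (unsymmetrical silyl ketal formation) works because monotriflate 15 is far less reactive than the bis(triflate), and of the two OH groups of 14 only the ring-B phenol is free to attack, the ring-D OH being hydrogen-bonded to and flanked by its ester.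

Step 13
Reactants: 16 silyl ketal (ring-A iodoaldehyde tethered through O–Si(t-Bu)2–O to ring B of the diarylalkyne)
Product: 18 silicon-bridged indenone (di-tert-butylsilylene bridge from O-4 of ring A to O-2′ of ring B; MOM ethers on rings B and C), via alkenylpalladium iodide 17 (not isolated)
Conditions: Pd(OAc)2 (10 mol%), NaOAc (4 equiv), n-Bu4NCl (1 equiv), DMA (0.01 M), 100 °C
Reagents that add atoms: none
Why: Proposed new method: a temporary-silicon-tethered Larock indenone annulation, in which zerovalent palladium formed from Pd(OAc)2 inserts into the C–I bond, the arylpalladium iodide adds syn across the tethered alkyne to give 17, the C–Pd bond of 17 adds to the neighbouring aldehyde, and the palladium alkoxide loses hydride (β-hydride elimination) to give the ketone and, with NaOAc, zerovalent palladium again. The closest known reaction is the intermolecular Larock annulation of 2-iodobenzaldehydes with diarylalkynes, which forms the same two bonds under these conditions, supported by known tethered Larock indole annulations and by palladium-catalysed couplings that tolerate di-tert-butylsilylene bis(aryl ether) tethers. The eight-membered 1,3-dioxa-2-silocine closes by 8-exo-dig carbopalladation (C3–C3a) and the five-membered ring then closes by 5-exo-trig addition of the alkenyl–palladium bond to the C=O (C1–C2). No stereocentre is formed, and the syn addition places palladium cis to ring A, which is the geometry the carbonyl addition needs. The selectivity needed is regiochemical twice over: ring A must bond to the alkyne carbon bearing the bulkier 2,6-dioxygenated ring B, against the usual steric preference, and through the ring carbon next to the C4 oxygen and not the one next to OMe; the O–Si–O bridge secures the first because the distal alkyne carbon could only be reached through a nine-membered ring holding a trans alkene, and the position of iodine in 4 secures the second. High dilution and the two tert-butyl groups on silicon, which hold the two aryloxy arms together (Thorpe–Ingold effect), should favour cyclisation over oligomerisation and over direct C–H arylation of ring B.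

Step 14
Reactants: 18 silicon-bridged indenone
Product: 19 methyl 6-hydroxy-2-{2-[4-hydroxy-3-(2-hydroxy-6-(methoxymethoxy)-4-methylphenyl)-6-methoxy-1-oxo-1H-inden-2-yl]-4-methoxy-6-(methoxymethoxy)phenoxy}-4-methylbenzoate
Conditions: HF·pyridine, pyridine, THF, 0 °C → rt
Reagents that add atoms: none
Why: Fluoride-mediated cleavage of the two aryl O–Si bonds (desilylation) removes the tether as the difluorosilane and leaves the MOM ethers and the methyl ester untouched.

Step 15
Reactants: 19 methyl 6-hydroxy-2-{2-[4-hydroxy-3-(2-hydroxy-6-(methoxymethoxy)-4-methylphenyl)-6-methoxy-1-oxo-1H-inden-2-yl]-4-methoxy-6-(methoxymethoxy)phenoxy}-4-methylbenzoate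
Product: 20 ascomindone B, methyl 2-{2-[3-(2,6-dihydroxy-4-methylphenyl)-4-hydroxy-6-methoxy-1-oxo-1H-inden-2-yl]-6-hydroxy-4-methoxyphenoxy}-6-hydroxy-4-methylbenzoate
Conditions: HCl (3 M in MeOH), THF, 40 °C
Reagents that add atoms: none
Why: Acid-catalysed acetal exchange with methanol (MOM removal) frees the last two phenols, and in methanol the methyl ester can only exchange with itself.

**Compound list**

1 | 3-hydroxy-5-methoxybenzaldehyde | O=Cc1cc(O)cc(OC)c1 | starting material
2 | 3-formyl-5-methoxyphenyl acetate | CC(=O)Oc1cc(C=O)cc(OC)c1 | intermediate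
3 | 3-formyl-2-iodo-5-methoxyphenyl acetate | CC(=O)Oc1cc(OC)cc(C=O)c1I | intermediate
4 | 3-hydroxy-2-iodo-5-methoxybenzaldehyde | O=Cc1cc(OC)cc(O)c1I | intermediate
5 | 2-iodo-5-methoxy-3-(methoxymethoxy)benzaldehyde | O=Cc1cc(OC)cc(OCOC)c1I | intermediate
6 | methyl 2,6-dihydroxy-4-methylbenzoate | COC(=O)c1c(O)cc(C)cc1O | starting material
7 | methyl 2-[2-formyl-4-methoxy-6-(methoxymethoxy)phenoxy]-6-hydroxy-4-methylbenzoate | COC(=O)c1c(O)cc(C)cc1Oc1c(C=O)cc(OC)cc1OCOC | intermediate
8 | methyl 2-[2-ethynyl-4-methoxy-6-(methoxymethoxy)phenoxy]-6-hydroxy-4-methylbenzoate | COC(=O)c1c(O)cc(C)cc1Oc1c(C#C)cc(OC)cc1OCOC | intermediate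
9 | orcinol (5-methylbenzene-1,3-diol) | Cc1cc(O)cc(O)c1 | starting material
10 | 2-iodo-5-methylbenzene-1,3-diol | Cc1cc(O)c(I)c(O)c1 | intermediate
11 | 2-iodo-3-(methoxymethoxy)-5-methylphenol | Cc1cc(O)c(I)c(OCOC)c1 | intermediate
12 | 2-iodo-3-(methoxymethoxy)-5-methylphenyl acetate | CC(=O)Oc1cc(C)cc(OCOC)c1I | intermediate
13 | methyl 2-[2-{[2-acetoxy-6-(methoxymethoxy)-4-methylphenyl]ethynyl}-4-methoxy-6-(methoxymethoxy)phenoxy]-6-hydroxy-4-methylbenzoate | COC(=O)c1c(O)cc(C)cc1Oc1c(C#Cc2c(OC(C)=O)cc(C)cc2OCOC)cc(OC)cc1OCOC | intermediate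
14 | methyl 6-hydroxy-2-[2-{[2-hydroxy-6-(methoxymethoxy)-4-methylphenyl]ethynyl}-4-methoxy-6-(methoxymethoxy)phenoxy]-4-methylbenzoate | COC(=O)c1c(O)cc(C)cc1Oc1c(C#Cc2c(O)cc(C)cc2OCOC)cc(OC)cc1OCOC | intermediate
15 | di-tert-butyl(3-formyl-2-iodo-5-methoxyphenoxy)silyl trifluoromethanesulfonate (not isolated) | O=Cc1cc(OC)cc(O[Si](OS(=O)(=O)C(F)(F)F)(C(C)(C)C)C(C)(C)C)c1I | intermediate
16 | methyl 2-[2-({2-[di-tert-butyl(3-formyl-2-iodo-5-methoxyphenoxy)silyl]oxy-6-(methoxymethoxy)-4-methylphenyl}ethynyl)-4-methoxy-6-(methoxymethoxy)phenoxy]-6-hydroxy-4-methylbenzoate (silyl ketal) | O=Cc1cc(OC)cc(O[Si](C(C)(C)C)(C(C)(C)C)Oc2cc(C)cc(OCOC)c2C#Cc2cc(OC)cc(OCOC)c2Oc2cc(C)cc(O)c2C(=O)OC)c1I | intermediate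
17 | alkenylpalladium iodide formed by 8-exo-dig carbopalladation of 16: ring A bonded to the alkyne carbon that bears ring B, palladium on the carbon that bears ring C and cis to ring A, aldehyde still present, ligands on palladium omitted (not isolated) | O=Cc1cc(OC)cc2O[Si](C(C)(C)C)(C(C)(C)C)Oc3cc(C)cc(OCOC)c3/C(c12)=C(/[Pd]I)c1cc(OC)cc(OCOC)c1Oc1cc(C)cc(O)c1C(=O)OC | intermediate
18 | silicon-bridged indenone: 6-methoxyinden-1-one whose O-4 and the ortho oxygen of the 3-aryl ring B are joined by Si(t-Bu)2 in an eight-membered 1,3-dioxa-2-silocine fused across C3–C3a; ring B also carries OMOM and methyl; C2 carries ring C (OMOM, OMe, aryloxy link to ring D with CO2Me, OH and methyl) | O=C1C(c2cc(OC)cc(OCOC)c2Oc2cc(C)cc(O)c2C(=O)OC)=C2c3c(cc(C)cc3OCOC)O[Si](C(C)(C)C)(C(C)(C)C)Oc3cc(OC)cc1c32 | intermediate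
19 | methyl 6-hydroxy-2-{2-[4-hydroxy-3-(2-hydroxy-6-(methoxymethoxy)-4-methylphenyl)-6-methoxy-1-oxo-1H-inden-2-yl]-4-methoxy-6-(methoxymethoxy)phenoxy}-4-methylbenzoate | COC(=O)c1c(O)cc(C)cc1Oc1c(OCOC)cc(OC)cc1C1=C(c2c(O)cc(C)cc2OCOC)c2c(O)cc(OC)cc2C1=O | intermediate
20 | ascomindone B, methyl 2-{2-[3-(2,6-dihydroxy-4-methylphenyl)-4-hydroxy-6-methoxy-1-oxo-1H-inden-2-yl]-6-hydroxy-4-methoxyphenoxy}-6-hydroxy-4-methylbenzoate | COC(=O)c1c(O)cc(C)cc1Oc1c(O)cc(OC)cc1C1=C(c2c(O)cc(C)cc2O)c2c(O)cc(OC)cc2C1=O | target

**Step count and risks**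

Total step count: 15. Longest linear sequence: 12 steps (steps 1, 2, 3, 4, 5, 6, 10, 11, 12, 13, 14, 15).

The three steps most likely to fail:

1. Step 13 (labelled step). The 8-exo-dig carbopalladation may be too slow for reasons of medium-ring strain and entropy. The arylpalladium species would then go into oligomerisation, protodeiodination or direct C–H arylation of ring B at its free ortho position, and acetate at 100 °C may also cleave the silyl ketal. Fallback with known chemistry: setting out from 5 and 13, the untethered Larock indenone annulation (Pd(OAc)2, NaOAc, n-Bu4NCl, DMA, 100 °C), which is established for 2-iodobenzaldehydes and diarylalkynes, should give methyl 2-{2-[3-(2-acetoxy-6-(methoxymethoxy)-4-methylphenyl)-6-methoxy-4-(methoxymethoxy)-1-oxo-1H-inden-2-yl]-4-methoxy-6-(methoxymethoxy)phenoxy}-6-hydroxy-4-methylbenzoate F1 together with its C2/C3 regioisomer. Regiochemistry here rests only on the polarisation of the alkyne by the more electron-rich ring B, against the steric preference, so the two indenones would have to be separated by chromatography. Treatment of F1 with 3 M HCl in MeOH at 40 °C would then cleave the three MOM ethers and the aryl acetate in one operation, and the fallback comes back to the route at 20.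

2. Step 5. C–O bond formation at a doubly ortho-substituted, electron-rich aryl iodide with a weakly nucleophilic, chelating salicylate phenoxide may be slow, so that protodeiodination, base-induced decay of the aldehyde or double arylation of 6 take over. Fallback (metal-free arylation with a diaryliodonium salt in place of copper catalysis): setting out from 3, oxidation with mCPBA and TsOH·H2O in MeCN followed by 1,3,5-trimethoxybenzene should give (2-acetoxy-6-formyl-4-methoxyphenyl)(2,4,6-trimethoxyphenyl)iodonium tosylate F2. F2 should transfer its less electron-rich, ortho-substituted aryl group to the phenoxide of 6 (K2CO3, MeCN, 40 °C) to give methyl 2-(2-acetoxy-6-formyl-4-methoxyphenoxy)-6-hydroxy-4-methylbenzoate F3. Cold methanolysis (K2CO3 cat., MeOH, 0 °C) would give methyl 2-(2-formyl-6-hydroxy-4-methoxyphenoxy)-6-hydroxy-4-methylbenzoate F4, and MOMCl (1 equiv) with i-Pr2NEt should alkylate only the phenol that is not hydrogen-bonded to the ester, which comes back to the route at 7.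

3. Step 12. The second Si–O bond at the crowded di-tert-butylsilicon centre may not form, so that monotriflate 15 ends as a silanol on work-up, or the salicylate OH of ring D may be silylated in competition. Fallback (a smaller tether built from a dichlorosilane): setting out from 4, i-Pr2SiCl2 (excess, imidazole, CH2Cl2, 0 °C, excess reagent removed in vacuo) should give chloro(3-formyl-2-iodo-5-methoxyphenoxy)diisopropylsilane F5. F5 with 14 and imidazole in DMF should give the diisopropylsilylene analogue of silyl ketal 16 F6. The conditions of step 13 would then give the diisopropylsilylene-bridged indenone F7, and HF·pyridine would remove the bridge, which comes back to the route at 19.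

**Further compounds**

F1 | step 13 | methyl 2-{2-[3-(2-acetoxy-6-(methoxymethoxy)-4-methylphenyl)-6-methoxy-4-(methoxymethoxy)-1-oxo-1H-inden-2-yl]-4-methoxy-6-(methoxymethoxy)phenoxy}-6-hydroxy-4-methylbenzoate | O=C1C(c2cc(OC)cc(OCOC)c2Oc2cc(C)cc(O)c2C(=O)OC)=C(c2c(OC(C)=O)cc(C)cc2OCOC)c2c(OCOC)cc(OC)cc12
F2 | step 5 | (2-acetoxy-6-formyl-4-methoxyphenyl)(2,4,6-trimethoxyphenyl)iodonium tosylate | CC(=O)Oc1cc(OC)cc(C=O)c1[I+]c1c(OC)cc(OC)cc1OC.Cc1ccc(S(=O)(=O)[O-])cc1
F3 | step 5 | methyl 2-(2-acetoxy-6-formyl-4-methoxyphenoxy)-6-hydroxy-4-methylbenzoate | COC(=O)c1c(O)cc(C)cc1Oc1c(C=O)cc(OC)cc1OC(C)=O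
F4 | step 5 | methyl 2-(2-formyl-6-hydroxy-4-methoxyphenoxy)-6-hydroxy-4-methylbenzoate | COC(=O)c1c(O)cc(C)cc1Oc1c(C=O)cc(OC)cc1O
F5 | step 12 | chloro(3-formyl-2-iodo-5-methoxyphenoxy)diisopropylsilane | O=Cc1cc(OC)cc(O[Si](Cl)(C(C)C)C(C)C)c1I
F6 | step 12 | diisopropylsilylene analogue of silyl ketal 16 | O=Cc1cc(OC)cc(O[Si](C(C)C)(C(C)C)Oc2cc(C)cc(OCOC)c2C#Cc2cc(OC)cc(OCOC)c2Oc2cc(C)cc(O)c2C(=O)OC)c1I
F7 | step 12 | diisopropylsilylene-bridged analogue of indenone 18 | O=C1C(c2cc(OC)cc(OCOC)c2Oc2cc(C)cc(O)c2C(=O)OC)=C2c3c(cc(C)cc3OCOC)O[Si](C(C)C)(C(C)C)Oc3cc(OC)cc1c32
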